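**Retrosynthetic overview**
1. Last C–C bond: C-2/C-3 of the side chain, by nickel-catalysed enantioconvergent reductive coupling of a C-3 benzylic radical (from an 8-(1-chloro-3-hydroxy-5-arylpentyl)flavanone) with an (E)-β-bromostyrene; the catalyst sets C-3.
2. The chloride comes from a syn-1,3-diol made in one pot by Ipc-boron aldol/LiBH4 reduction of an 8-formylflavanone with a 4-arylbutan-2-one; C-5 is set by relay from a temporary C-3 carbinol.
3. The (2S)-flavanone comes from palladium-catalysed asymmetric conjugate addition of an arylboronic acid to an 8-formylchromone.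
4. The chromone hub comes from phloroglucinol (C–H borylation/oxidation of a resorcinol ether) by formylation, 4-O-methylation, C-acetylation and enaminone cyclisation; symmetry fixes the ring A regiochemistry.
5. Ring order: ring A (bought arene), then pyranone ring C, then ring B and the two side-chain aryl rings attached as bought arenes.

Assumption: side-chain carbons are numbered C-1 (styryl CH) to C-7, so the target is a (2S)-flavanone with a (1E,3S,5S) side chain at C-8; in intermediates 22, 23 and 28 the pentyl chain is numbered 1′–5′ (C-1′ = future C-3, C-3′ = future C-5).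

**Step 1**
Reactants: 1 1,3-bis(trimethylsilyloxy)benzene
Product: 4 benzene-1,3,5-triol (phloroglucinol), via arylboronate 2 (not isolated), via silylated phenol 3 (not isolated)
Conditions: [Ir(OMe)(cod)]2 (1.5 mol %), dtbpy (3 mol %), B2pin2 (1.0 equiv), hexane, 60 °C; then Oxone (2KHSO5·KHSO4·K2SO4), acetone/H2O, rt, 10 min; then 1 M HCl, rt
Reagents that add atoms: potassium peroxymonosulfate (active part of Oxone), [K+].[O-]S(=O)(=O)OO
Why: sterically controlled iridium-catalysed C–H borylation goes to the only C–H without an ortho substituent (C-5), the C–B bond is oxidised in the same pot (one-pot borylation/oxidation), and the aryl trimethylsilyl ethers hydrolyse in the acidic aqueous medium.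

**Step 2**
Reactants: 4 phloroglucinol
Product: 6 2,4,6-trihydroxybenzaldehyde, via iminium chloride 5 (not isolated)
Conditions: POCl3 (1.1 equiv), DMF (1.2 equiv), EtOAc, 0 °C → rt; then H2O, 70 °C
Reagents that add atoms: N,N-dimethylformamide, CN(C)C=O; water, O
Why: Vilsmeier–Haack formylation, which stops at mono-substitution because the iminium salt deactivates the ring and precipitates.

**Step 3**
Reactants: 6 2,4,6-trihydroxybenzaldehyde
Product: 7 2,6-dihydroxy-4-methoxybenzaldehyde
Conditions: Me2SO4 (1.0 equiv), K2CO3 (1.0 equiv), acetone, rt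
Reagents that add atoms: dimethyl sulfate, COS(=O)(=O)OC
Why: Williamson methylation at the para OH, which is the most acidic and not hydrogen-bonded to the formyl group (the same selectivity as the 4-O-methylation of phloroacetophenone).

**Step 4**
Reactants: 7 2,6-dihydroxy-4-methoxybenzaldehyde
Product: 9 3-acetyl-2,6-dihydroxy-4-methoxybenzaldehyde, via difluoroboron chelate 8 (not isolated)
Conditions: AcOH, BF3·OEt2, 80 °C; then aq. NaOAc, 60 °C
Reagents that add atoms: acetic acid, CC(=O)O
Why: boron trifluoride-mediated Friedel–Crafts C-acylation of a phloroglucinol-type ring; the two free positions are equivalent by symmetry, so the acetyl can only enter between an OH and the OMe.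

**Step 5**
Reactants: 9 3-acetyl-2,6-dihydroxy-4-methoxybenzaldehyde
Product: 10 3-acetyl-2-hydroxy-4-methoxy-6-(triisopropylsilyloxy)benzaldehyde
Conditions: TIPSCl (1.05 equiv), imidazole, DMF, 0 °C
Reagents that add atoms: chlorotriisopropylsilane, CC(C)[Si](Cl)(C(C)C)C(C)C
Why: selective silyl ether formation at 6-OH, because 2-OH is buried between two carbonyl groups and strongly hydrogen-bonded.

**Step 6**
Reactants: 10 3-acetyl-2-hydroxy-4-methoxy-6-(triisopropylsilyloxy)benzaldehyde
Product: 12 5-methoxy-4-oxo-7-(triisopropylsilyloxy)-4H-chromene-8-carbaldehyde, via enaminone 11 (not isolated)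
Conditions: Me2NCH(OMe)2, toluene, 90 °C; then conc. HCl, CH2Cl2, rt
Reagents that add atoms: N,N-dimethylformamide dimethyl acetal, COC(OC)N(C)C
Why: enaminone formation at the acetyl CH3 followed by acid-induced cyclisation with loss of Me2NH (standard chromone synthesis); only 2-OH is free, so ring C closes next to the formyl-bearing carbon, which becomes C-8.

**Step 7**
Reactants: 13 (4-bromophenoxy)(tert-butyl)dimethylsilane
Product: 16 [4-(tert-butyldimethylsilyloxy)phenyl]boronic acid, via aryllithium 14 (not isolated), via lithium borate 15 (not isolated)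
Conditions: n-BuLi, THF, −78 °C; B(Oi-Pr)3, −78 °C → rt; then 1 M HCl to pH 5
Reagents that add atoms: triisopropyl borate, CC(C)OB(OC(C)C)OC(C)C; water, O
Why: bromine–lithium exchange, borylation and hydrolysis; the aryl silyl ether survives the cold organolithium and the mildly acidic work-up.

**Step 8**
Reactants: 12 5-methoxy-4-oxo-7-(triisopropylsilyloxy)-4H-chromene-8-carbaldehyde; 16 [4-(tert-butyldimethylsilyloxy)phenyl]boronic acid
Product: 17 (2S)-2-[4-(tert-butyldimethylsilyloxy)phenyl]-5-methoxy-4-oxo-7-(triisopropylsilyloxy)chromane-8-carbaldehyde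
Conditions: Pd(OCOCF3)2 (5 mol %), (R)-t-BuPyOx (6 mol %), NH4PF6 (30 mol %), H2O (5 equiv), ClCH2CH2Cl, 60 °C
Reagents that add atoms: none
Why: palladium-catalysed asymmetric conjugate addition of an arylboronic acid to a chromone (pyridine-oxazoline system); the ligand antipode sets C-2 as S (facial sense by analogy with 3-substituted cyclohexenones), and the hindered formyl group flanked by two oxygens is a much poorer acceptor for aryl-palladium than the enone.

**Step 9**
Reactants: 18 tert-butyl(4-iodophenoxy)dimethylsilane; 19 but-3-en-2-ol (racemic)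
Product: 20 4-[4-(tert-butyldimethylsilyloxy)phenyl]butan-2-one
Conditions: Pd(OAc)2 (3 mol %), n-Bu4NCl, NaHCO3, DMF, 50 °C
Reagents that add atoms: none
Why: Heck reaction of an allylic alcohol (Jeffery conditions); β-hydride elimination toward the carbinol gives the enol and hence the saturated methyl ketone.

**Step 10**
Reactants: 20 4-[4-(tert-butyldimethylsilyloxy)phenyl]butan-2-one; 17 (2S)-8-formylflavanone
Product: 23 (2S)-2-[4-(tert-butyldimethylsilyloxy)phenyl]-8-{(1S,3S)-5-[4-(tert-butyldimethylsilyloxy)phenyl]-1,3-dihydroxypentyl}-5-methoxy-7-(triisopropylsilyloxy)chroman-4-one, via boron enolate 21 (not isolated), via boron aldolate 22 (not isolated)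
Conditions: 20 (1.3 equiv), (+)-Ipc2BCl (1.2 equiv), Et3N, Et2O, −78 → 0 °C; 17, −78 → −20 °C; LiBH4, −78 °C; then H2O2, pH 7 buffer, MeOH, 0 °C
Reagents that add atoms: none
Why: Paterson boron aldol–reduction: kinetic methyl-side enolisation, Ipc-controlled si-face attack on the aldehyde gives the (1′S) aldolate, and LiBH4 reduction through the six-membered boron chelate gives the 1,3-syn diol, so C-3′ (future C-5) is set as S by relay from C-1′.

**Step 11**
Reactants: 13 (4-bromophenoxy)(tert-butyl)dimethylsilane; 24 (E)-1,2-dibromoethene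
Product: 27 {4-[(E)-2-bromoethenyl]phenoxy}(tert-butyl)dimethylsilane, via arylmagnesium bromide 25 (not isolated), via arylzinc chloride 26 (not isolated)
Conditions: Mg, THF, 50 °C; ZnCl2, 0 °C; then 24 (4 equiv), Pd(PPh3)4 (3 mol %), THF, rt
Reagents that add atoms: none
Why: Negishi mono-coupling of the dibromoalkene, used in excess to suppress double arylation, with retention of the E geometry.

**Step 12**
Reactants: 23 syn-1,3-diol; 27 (E)-vinyl bromide
Product: 29 (2S)-2-[4-(tert-butyldimethylsilyloxy)phenyl]-8-{(1E,3S,5S)-1,7-bis[4-(tert-butyldimethylsilyloxy)phenyl]-5-hydroxyhept-1-en-3-yl}-5-methoxy-7-(triisopropylsilyloxy)chroman-4-one, via benzylic chloride 28 (not isolated)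
Conditions: HCl (4 M in dioxane), CH2Cl2, 0 °C, then evaporate; NiCl2·dme (10 mol %), (3aR,3a′R,8aS,8a′S)-2,2′-(cyclopropane-1,1-diyl)bis(3a,8a-dihydro-8H-indeno[1,2-d]oxazole) (11 mol %), Mn powder (3 equiv), NaI (0.5 equiv), DMA, 0 °C
Reagents that add atoms: none
Why: Proposed new method: extension of the nickel-catalysed asymmetric reductive cross-coupling of secondary benzylic chlorides with vinyl bromides (closest known reaction type) to a di-ortho-oxygenated chloride bearing a free γ-hydroxyl on a complete flavanone; the activated benzylic OH alone is exchanged for chloride by an SN1 path, monovalent nickel abstracts chlorine to give a planar benzylic radical (both chloride epimers converge), the radical is captured by the bisoxazoline-bound alkenylnickel bromide, and reductive elimination from trivalent nickel sets C-3 as S under catalyst control (ligand antipode chosen by analogy with 1-arylalkyl chlorides) with retention of the E-alkene.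

**Step 13**
Reactants: 29 tetrasilyl ether
Product: 30 (2S)-7-hydroxy-8-[(1E,3S,5S)-5-hydroxy-1,7-bis(4-hydroxyphenyl)hept-1-en-3-yl]-2-(4-hydroxyphenyl)-5-methoxychroman-4-one (CNP0191649.2)
Conditions: n-Bu4NF (5 equiv), AcOH (5 equiv), THF, 0 °C → rt
Reagents that add atoms: none
Why: fluoride cleavage of the four aryl silyl ethers, buffered with acetic acid so that neither base (C-2 epimerisation by ring opening) nor strong acid (ionisation at the styrene or the C-3–aryl bond) is present.

**Compound list**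
1 | 1,3-bis(trimethylsilyloxy)benzene | C[Si](C)(C)Oc1cccc(O[Si](C)(C)C)c1 | starting material
2 | 2-[3,5-bis(trimethylsilyloxy)phenyl]-4,4,5,5-tetramethyl-1,3,2-dioxaborolane | C[Si](C)(C)Oc1cc(O[Si](C)(C)C)cc(c1)B1OC(C)(C)C(C)(C)O1 | intermediate
3 | 3,5-bis(trimethylsilyloxy)phenol | C[Si](C)(C)Oc1cc(O)cc(O[Si](C)(C)C)c1 | intermediate
4 | benzene-1,3,5-triol (phloroglucinol) | Oc1cc(O)cc(O)c1 | intermediate
5 | [(2,4,6-trihydroxyphenyl)methylidene]dimethylammonium chloride | C[N+](C)=Cc1c(O)cc(O)cc1O.[Cl-] | intermediate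
6 | 2,4,6-trihydroxybenzaldehyde | O=Cc1c(O)cc(O)cc1O | intermediate
7 | 2,6-dihydroxy-4-methoxybenzaldehyde | COc1cc(O)c(C=O)c(O)c1 | intermediate
8 | difluoroboron chelate of 9 (BF2 bridging the 2-O and the acetyl oxygen) | CC1=[O+][B-](F)(F)Oc2c(C=O)c(O)cc(OC)c12 | intermediate
9 | 3-acetyl-2,6-dihydroxy-4-methoxybenzaldehyde | COc1cc(O)c(C=O)c(O)c1C(C)=O | intermediate
10 | 3-acetyl-2-hydroxy-4-methoxy-6-(triisopropylsilyloxy)benzaldehyde | COc1cc(O[Si](C(C)C)(C(C)C)C(C)C)c(C=O)c(O)c1C(C)=O | intermediate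
11 | 3-[(E)-3-(dimethylamino)prop-2-enoyl]-2-hydroxy-4-methoxy-6-(triisopropylsilyloxy)benzaldehyde | COc1cc(O[Si](C(C)C)(C(C)C)C(C)C)c(C=O)c(O)c1C(=O)/C=C/N(C)C | intermediate
12 | 5-methoxy-4-oxo-7-(triisopropylsilyloxy)-4H-chromene-8-carbaldehyde | COc1cc(O[Si](C(C)C)(C(C)C)C(C)C)c(C=O)c2occc(=O)c12 | intermediate
13 | (4-bromophenoxy)(tert-butyl)dimethylsilane | CC(C)(C)[Si](C)(C)Oc1ccc(Br)cc1 | starting material
14 | [4-(tert-butyldimethylsilyloxy)phenyl]lithium | [Li]c1ccc(O[Si](C)(C)C(C)(C)C)cc1 | intermediate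
15 | lithium [4-(tert-butyldimethylsilyloxy)phenyl]tri(propan-2-yloxy)borate | [Li+].CC(C)O[B-](OC(C)C)(OC(C)C)c1ccc(O[Si](C)(C)C(C)(C)C)cc1 | intermediate
16 | [4-(tert-butyldimethylsilyloxy)phenyl]boronic acid | OB(O)c1ccc(O[Si](C)(C)C(C)(C)C)cc1 | intermediate
17 | (2S)-2-[4-(tert-butyldimethylsilyloxy)phenyl]-5-methoxy-4-oxo-7-(triisopropylsilyloxy)chromane-8-carbaldehyde | COc1cc(O[Si](C(C)C)(C(C)C)C(C)C)c(C=O)c2O[C@H](c3ccc(O[Si](C)(C)C(C)(C)C)cc3)CC(=O)c12 | intermediate
18 | tert-butyl(4-iodophenoxy)dimethylsilane | CC(C)(C)[Si](C)(C)Oc1ccc(I)cc1 | starting material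
19 | but-3-en-2-ol (racemic) | CC(O)C=C | starting material
20 | 4-[4-(tert-butyldimethylsilyloxy)phenyl]butan-2-one | CC(=O)CCc1ccc(O[Si](C)(C)C(C)(C)C)cc1 | intermediate
21 | diisopinocampheylboron enolate of 20 (terminal, CH2=C(OBIpc2)–) | C=C(CCc1ccc(O[Si](C)(C)C(C)(C)C)cc1)OB([C@H]1C[C@H]2C[C@@H]([C@@H]1C)C2(C)C)[C@H]1C[C@H]2C[C@@H]([C@@H]1C)C2(C)C | intermediate
22 | (1′S)-boron aldolate: O-BIpc2 derivative of the β-hydroxy ketone from 17 + 20 | COc1cc(O[Si](C(C)C)(C(C)C)C(C)C)c([C@@H](OB([C@H]3C[C@H]4C[C@@H]([C@@H]3C)C4(C)C)[C@H]3C[C@H]4C[C@@H]([C@@H]3C)C4(C)C)CC(=O)CCc3ccc(O[Si](C)(C)C(C)(C)C)cc3)c2O[C@H](c3ccc(O[Si](C)(C)C(C)(C)C)cc3)CC(=O)c12 | intermediate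
23 | (2S)-2-[4-(tert-butyldimethylsilyloxy)phenyl]-8-{(1S,3S)-5-[4-(tert-butyldimethylsilyloxy)phenyl]-1,3-dihydroxypentyl}-5-methoxy-7-(triisopropylsilyloxy)chroman-4-one | COc1cc(O[Si](C(C)C)(C(C)C)C(C)C)c([C@@H](O)C[C@@H](O)CCc3ccc(O[Si](C)(C)C(C)(C)C)cc3)c2O[C@H](c3ccc(O[Si](C)(C)C(C)(C)C)cc3)CC(=O)c12 | intermediate
24 | (E)-1,2-dibromoethene | Br/C=C/Br | starting material
25 | [4-(tert-butyldimethylsilyloxy)phenyl]magnesium bromide | Br[Mg]c1ccc(O[Si](C)(C)C(C)(C)C)cc1 | intermediate
26 | [4-(tert-butyldimethylsilyloxy)phenyl]zinc chloride | Cl[Zn]c1ccc(O[Si](C)(C)C(C)(C)C)cc1 | intermediate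
27 | {4-[(E)-2-bromoethenyl]phenoxy}(tert-butyl)dimethylsilane | Br/C=C/c1ccc(O[Si](C)(C)C(C)(C)C)cc1 | intermediate
28 | (2S)-2-[4-(tert-butyldimethylsilyloxy)phenyl]-8-{(3S)-1-chloro-3-hydroxy-5-[4-(tert-butyldimethylsilyloxy)phenyl]pentyl}-5-methoxy-7-(triisopropylsilyloxy)chroman-4-one (both C-1′ epimers) | COc1cc(O[Si](C(C)C)(C(C)C)C(C)C)c(C(Cl)C[C@@H](O)CCc3ccc(O[Si](C)(C)C(C)(C)C)cc3)c2O[C@H](c3ccc(O[Si](C)(C)C(C)(C)C)cc3)CC(=O)c12 | intermediate
29 | (2S)-2-[4-(tert-butyldimethylsilyloxy)phenyl]-8-{(1E,3S,5S)-1,7-bis[4-(tert-butyldimethylsilyloxy)phenyl]-5-hydroxyhept-1-en-3-yl}-5-methoxy-7-(triisopropylsilyloxy)chroman-4-one | COc1cc(O[Si](C(C)C)(C(C)C)C(C)C)c([C@H](/C=C/c3ccc(O[Si](C)(C)C(C)(C)C)cc3)C[C@@H](O)CCc3ccc(O[Si](C)(C)C(C)(C)C)cc3)c2O[C@H](c3ccc(O[Si](C)(C)C(C)(C)C)cc3)CC(=O)c12 | intermediate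
30 | (2S)-7-hydroxy-8-[(1E,3S,5S)-5-hydroxy-1,7-bis(4-hydroxyphenyl)hept-1-en-3-yl]-2-(4-hydroxyphenyl)-5-methoxychroman-4-one | COc1cc(O)c([C@H](/C=C/c2ccc(O)cc2)C[C@@H](O)CCc2ccc(O)cc2)c2c1C(=O)C[C@@H](c1ccc(O)cc1)O2 | target

**Step count**
Total steps: 13 (steps 7, 9 and 11 make the three aryl building blocks).
Longest linear sequence: 10 steps (1, 2, 3, 4, 5, 6, 8, 10, 12, 13).

**Steps most likely to fail**

Step 12 is the most likely to fail. Chloride 28 is a 2,6-dioxygenated, para-methoxy benzylic chloride, so ionisation and elimination to the 8-alkenylflavanone compete. Capture of a di-ortho-substituted radical at nickel may also be slow, which would lower yield and selectivity at C-3. The fallback keeps a radical C–C bond formation but changes metal and partner: copper instead of nickel, and an alkenylboron nucleophile instead of the alkenyl bromide. It sets out from diol 23 and vinyl bromide 27. Treating 23 with Me3SiBr (CH2Cl2, −20 °C) gives the benzylic bromide F1. Treating 27 with B2pin2, PdCl2(dppf) and KOPh (toluene, 50 °C) gives the (E)-alkenyl pinacol boronate F2. F1 and F2 are joined by an enantioconvergent copper-catalysed radical C(sp3)–C(sp2) coupling (CuI, a cinchona-derived anionic N,N,P ligand, LiOt-Bu pre-mixed with F2, DMF, 0 °C). The route is rejoined at 29.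

Step 10 is the second risk. Ipc-boron aldols of methyl ketones give only moderate facial control, the formyl group is flanked by two oxygens, and LiBH4 must spare the C-4 ketone. Material from wrong-face attack would end up after step 12 as the (3S,5R) 1,3-diastereomer, which should be separable by chromatography. The fallback takes C-5 from a resolved epoxide instead of by relay. It sets out from Grignard reagent 25 and aldehyde 17. Coupling 25 with 4-bromobut-1-ene (Li2CuCl4 cat., THF) gives the 4-arylbut-1-ene F5, and mCPBA gives the racemic epoxide F6. Hydrolytic kinetic resolution with (S,S)-(salen)Co(OAc) and 0.55 equiv H2O leaves the (S)-epoxide F7. Reductive lithiation (lithium 4,4′-di-tert-butylbiphenylide, THF, −78 °C) opens it at the primary carbon to the β-lithio alkoxide F8. After transmetalation with CeCl3, F8 adds to 17 to give 23 together with the C-1′ epimer of 23 F9. Both are chlorinated as in step 12, and the route is rejoined at chloride 28.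

Step 8 is the third risk. Aryl-palladium could add to the formyl group, the electron-rich boronic acid can protodeboronate, and the selectivity on a 5,7-dioxygenated chromone is untested. The fallback closes ring C by oxa-Michael addition instead of arylating a preformed pyranone. It sets out from acetophenone 10 and aryllithium 14. Quenching 14 with DMF gives 4-(tert-butyldimethylsilyloxy)benzaldehyde F3. Claisen–Schmidt condensation of 10 with F3 (pyrrolidine, MeCN, rt) gives the 2′-hydroxychalcone F4. A quinidine- or quinine-derived bifunctional thiourea (10 mol %, toluene, rt), of the series that gives the (2S)-flavanone, closes F4 by enantioselective intramolecular oxa-Michael addition, and the route is rejoined at 17.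

**Further compounds**
F1 | step 12 | (2S)-8-{(3S)-1-bromo-3-hydroxy-5-[4-(tert-butyldimethylsilyloxy)phenyl]pentyl}-2-[4-(tert-butyldimethylsilyloxy)phenyl]-5-methoxy-7-(triisopropylsilyloxy)chroman-4-one (both C-1′ epimers) | COc1cc(O[Si](C(C)C)(C(C)C)C(C)C)c(C(Br)C[C@@H](O)CCc3ccc(O[Si](C)(C)C(C)(C)C)cc3)c2O[C@H](c3ccc(O[Si](C)(C)C(C)(C)C)cc3)CC(=O)c12
F2 | step 12 | tert-butyldimethyl{4-[(E)-2-(4,4,5,5-tetramethyl-1,3,2-dioxaborolan-2-yl)ethenyl]phenoxy}silane | CC(C)(C)[Si](C)(C)Oc1ccc(/C=C/B2OC(C)(C)C(C)(C)O2)cc1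
F3 | step 8 | 4-(tert-butyldimethylsilyloxy)benzaldehyde | CC(C)(C)[Si](C)(C)Oc1ccc(C=O)cc1
F4 | step 8 | 3-{(E)-3-[4-(tert-butyldimethylsilyloxy)phenyl]prop-2-enoyl}-2-hydroxy-4-methoxy-6-(triisopropylsilyloxy)benzaldehyde | COc1cc(O[Si](C(C)C)(C(C)C)C(C)C)c(C=O)c(O)c1C(=O)/C=C/c1ccc(O[Si](C)(C)C(C)(C)C)cc1
F5 | step 10 | [4-(but-3-en-1-yl)phenoxy](tert-butyl)dimethylsilane | C=CCCc1ccc(O[Si](C)(C)C(C)(C)C)cc1
F6 | step 10 | racemic tert-butyldimethyl{4-[2-(oxiran-2-yl)ethyl]phenoxy}silane | C(Cc1ccc(O[Si](C)(C)C(C)(C)C)cc1)C1CO1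
F7 | step 10 | tert-butyldimethyl(4-{2-[(2S)-oxiran-2-yl]ethyl}phenoxy)silane | C1O[C@H]1CCc1ccc(O[Si](C)(C)C(C)(C)C)cc1
F8 | step 10 | lithium (2R)-4-[4-(tert-butyldimethylsilyloxy)phenyl]-1-lithiobutan-2-olate | [Li]C[C@@H](O[Li])CCc1ccc(O[Si](C)(C)C(C)(C)C)cc1
F9 | step 10 | (2S)-2-[4-(tert-butyldimethylsilyloxy)phenyl]-8-{(1R,3S)-5-[4-(tert-butyldimethylsilyloxy)phenyl]-1,3-dihydroxypentyl}-5-methoxy-7-(triisopropylsilyloxy)chroman-4-one | COc1cc(O[Si](C(C)C)(C(C)C)C(C)C)c([C@H](O)C[C@@H](O)CCc3ccc(O[Si](C)(C)C(C)(C)C)cc3)c2O[C@H](c3ccc(O[Si](C)(C)C(C)(C)C)cc3)CC(=O)c12
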